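**Assumption:** the target has no stereocentre and no stereogenic double bond, so it is achiral and no enantiocontrol is needed.

**Retrosynthetic overview**
- The target comes from one global hydrogenation (C≡C, C=C and O‑benzyl) of a benzyl-protected enynone.
- The enynone comes from dehydration of a β‑hydroxy ketone.
- Key C–C bond (C2–C3 of the nonanone chain): directed intermolecular aldol addition of the lithium enolate of 2',6'‑dimethoxyacetophenone to 7‑[4‑(benzyloxy)phenyl]hept‑6‑ynal.
- The aldehyde comes from oxidation of the alcohol made by Sonogashira coupling of 1‑(benzyloxy)‑4‑iodobenzene (from 4‑iodophenol) with hept‑6‑yn‑1‑ol.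
- No ring is formed; both benzene rings are bought.

**Route**

Step 1
Reactants: 1 4‑iodophenol
Product: 2 1‑(benzyloxy)‑4‑iodobenzene
Conditions: BnBr, K2CO3, acetone, reflux
Reagents that add atoms: benzyl bromide, BrCc1ccccc1
Why: Williamson ether synthesis (SN2 of the phenoxide on a benzylic bromide) is near-quantitative and installs a phenol protecting group that survives base, enolate and oxidation chemistry and is removed in the final hydrogenation.

Step 2
Reactants: 2 1‑(benzyloxy)‑4‑iodobenzene; 3 hept‑6‑yn‑1‑ol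
Product: 4 7‑[4‑(benzyloxy)phenyl]hept‑6‑yn‑1‑ol
Conditions: PdCl2(PPh3)2 (2 mol%), CuI (4 mol%), Et3N, THF (degassed), rt
Reagents that add atoms: none
Why: Sonogashira coupling of an aryl iodide with a terminal alkyne proceeds at room temperature, tolerates the free primary alcohol and the benzyl ether, and delivers the complete aryl‑C7 chain.

Step 3
Reactants: 4 7‑[4‑(benzyloxy)phenyl]hept‑6‑yn‑1‑ol
Product: 5 7‑[4‑(benzyloxy)phenyl]hept‑6‑ynal
Conditions: TEMPO (10 mol%), PhI(OAc)2, CH2Cl2, rt
Reagents that add atoms: none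
Why: TEMPO/BAIB oxidation (oxoammonium-mediated) takes a primary alcohol to the aldehyde without over-oxidation under anhydrous conditions and leaves the internal alkyne and the benzyl ether untouched.

Step 4
Reactants: 6 1‑(2,6‑dimethoxyphenyl)ethan‑1‑one; 5 7‑[4‑(benzyloxy)phenyl]hept‑6‑ynal
Product: 9 rac‑9‑[4‑(benzyloxy)phenyl]‑1‑(2,6‑dimethoxyphenyl)‑3‑hydroxynon‑8‑yn‑1‑one, via lithium enolate 7 (not isolated), via lithium aldolate 8 (not isolated)
Conditions: LDA, THF, −78 °C; then 5, THF, −78 °C; AcOH quench at −78 °C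
Reagents that add atoms: none
Why: Directed (crossed) aldol addition: the methyl ketone has only one enolisable side, so LDA gives a single pre-formed lithium enolate that adds to the aldehyde at −78 °C faster than proton transfer, and the cold acidic quench prevents retro-aldol; the new carbinol centre is formed racemic and is removed in step 5.

Step 5
Reactants: 9 rac‑9‑[4‑(benzyloxy)phenyl]‑1‑(2,6‑dimethoxyphenyl)‑3‑hydroxynon‑8‑yn‑1‑one
Product: 11 (E)‑9‑[4‑(benzyloxy)phenyl]‑1‑(2,6‑dimethoxyphenyl)non‑2‑en‑8‑yn‑1‑one, via β‑mesyloxy ketone 10 (not isolated)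
Conditions: MsCl, Et3N, CH2Cl2, 0 °C; then DBU, 0 °C to rt
Reagents that add atoms: none
Why: Mesylation followed by E1cB elimination of the β‑sulfonyloxy ketone gives the conjugated (E)‑enone under mild conditions; the alkene geometry is irrelevant because the double bond is saturated in step 6.

Step 6
Reactants: 11 (E)‑9‑[4‑(benzyloxy)phenyl]‑1‑(2,6‑dimethoxyphenyl)non‑2‑en‑8‑yn‑1‑one
Product: 13 1‑(2,6‑dimethoxyphenyl)‑9‑(4‑hydroxyphenyl)nonan‑1‑one, via saturated benzyl ether 12 (not isolated)
Conditions: H2 (1 atm), 10% Pd/C, EtOAc/EtOH, rt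
Reagents that add atoms: none
Why: Heterogeneous catalytic hydrogenation saturates the alkyne and the enone C=C and then hydrogenolyses the aryl benzyl ether, while the di‑ortho‑substituted, twisted aryl ketone and the methyl ethers are inert at 1 atm and room temperature.

**Compound list**
1 | 4‑iodophenol | Oc1ccc(I)cc1 | starting material
2 | 1‑(benzyloxy)‑4‑iodobenzene | Ic1ccc(OCc2ccccc2)cc1 | intermediate
3 | hept‑6‑yn‑1‑ol | OCCCCCC#C | starting material
4 | 7‑[4‑(benzyloxy)phenyl]hept‑6‑yn‑1‑ol | OCCCCCC#Cc1ccc(OCc2ccccc2)cc1 | intermediate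
5 | 7‑[4‑(benzyloxy)phenyl]hept‑6‑ynal | O=CCCCCC#Cc1ccc(OCc2ccccc2)cc1 | intermediate
6 | 1‑(2,6‑dimethoxyphenyl)ethan‑1‑one (2',6'‑dimethoxyacetophenone) | CC(=O)c1c(OC)cccc1OC | starting material
7 | lithium 1‑(2,6‑dimethoxyphenyl)ethen‑1‑olate (lithium enolate of 6) | [Li+].[O-]C(=C)c1c(OC)cccc1OC | intermediate
8 | lithium rac‑9‑[4‑(benzyloxy)phenyl]‑1‑(2,6‑dimethoxyphenyl)‑1‑oxonon‑8‑yn‑3‑olate (lithium aldolate) | [Li+].[O-]C(CC(=O)c1c(OC)cccc1OC)CCCCC#Cc1ccc(OCc2ccccc2)cc1 | intermediate
9 | rac‑9‑[4‑(benzyloxy)phenyl]‑1‑(2,6‑dimethoxyphenyl)‑3‑hydroxynon‑8‑yn‑1‑one | COc1cccc(OC)c1C(=O)CC(O)CCCCC#Cc1ccc(OCc2ccccc2)cc1 | intermediate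
10 | rac‑9‑[4‑(benzyloxy)phenyl]‑1‑(2,6‑dimethoxyphenyl)‑1‑oxonon‑8‑yn‑3‑yl methanesulfonate | COc1cccc(OC)c1C(=O)CC(OS(C)(=O)=O)CCCCC#Cc1ccc(OCc2ccccc2)cc1 | intermediate
11 | (E)‑9‑[4‑(benzyloxy)phenyl]‑1‑(2,6‑dimethoxyphenyl)non‑2‑en‑8‑yn‑1‑one | COc1cccc(OC)c1C(=O)/C=C/CCCCC#Cc1ccc(OCc2ccccc2)cc1 | intermediate
12 | 9‑[4‑(benzyloxy)phenyl]‑1‑(2,6‑dimethoxyphenyl)nonan‑1‑one | COc1cccc(OC)c1C(=O)CCCCCCCCc1ccc(OCc2ccccc2)cc1 | intermediate
13 | 1‑(2,6‑dimethoxyphenyl)‑9‑(4‑hydroxyphenyl)nonan‑1‑one (CNP0078073.0) | COc1cccc(OC)c1C(=O)CCCCCCCCc1ccc(O)cc1 | target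

**Totals**
Total step count: 6. Longest linear sequence: 6 steps (1 → 2 → 4 → 5 → 9 → 11 → 13); ketone 6 enters at step 4.

**Steps most likely to fail, with fallbacks**

Step 4 (aldol addition). The risks are enolisation or self-condensation of aldehyde 5 and retro-aldol on warming. The fallback sets out from 6 and comes back at 9. Ketone 6 is silylated (TMSOTf, Et3N, CH2Cl2, 0 °C) to the silyl enol ether [1‑(2,6‑dimethoxyphenyl)ethenyl]oxy(trimethyl)silane F1. F1 is then combined with aldehyde 5 in a Lewis-acid-mediated Mukaiyama aldol addition (TiCl4, CH2Cl2, −78 °C, aqueous work-up). This forms the same C2–C3 bond under non-basic conditions where aldehyde enolisation and retro-aldol are not an issue.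

Step 5 (dehydration). The risks are retro-aldol under the basic conditions, chloride displacement of the mesylate, or a sluggish elimination. The fallback sets out from 9 and comes back at 11. Aldol 9 is acetylated (Ac2O, pyridine, cat. DMAP, CH2Cl2, rt) to the stable, purifiable β‑acetoxy ketone rac‑9‑[4‑(benzyloxy)phenyl]‑1‑(2,6‑dimethoxyphenyl)‑1‑oxonon‑8‑yn‑3‑yl acetate F2. F2 is then eliminated in a separate step with DBU in toluene at 60 °C to give enone 11. With the hydroxyl capped, no free aldolate can revert, and no sulfonyl chloride is involved.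

Step 6 (global hydrogenation). The risks are over-reduction of the aryl ketone or a stalled debenzylation. The fallback sets out from 11 and comes back at 13, and it runs only through compounds already in the list (entry F0 below). Enynone 11 is first hydrogenated over Pd/C poisoned with pyridine (H2 1 atm, EtOAc, rt). This saturates the alkyne and alkene but leaves the benzyl ether and ketone intact, so 12 is isolated and purified. The benzyl ether of 12 is then removed by catalytic transfer hydrogenolysis (Pd(OH)2/C, cyclohexa‑1,4‑diene, EtOH, rt), which does not touch aryl ketones, to give 13.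

**Further compounds**
F1 | step 4 | [1‑(2,6‑dimethoxyphenyl)ethenyl]oxy(trimethyl)silane | C=C(O[Si](C)(C)C)c1c(OC)cccc1OC
F2 | step 5 | rac‑9‑[4‑(benzyloxy)phenyl]‑1‑(2,6‑dimethoxyphenyl)‑1‑oxonon‑8‑yn‑3‑yl acetate | COc1cccc(OC)c1C(=O)CC(OC(C)=O)CCCCC#Cc1ccc(OCc2ccccc2)cc1
F0 | step 6 | none | none
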